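**Stereochemistry assumption:** the target SMILES has no stereocentres and no axial descriptor. The C4–C4′ bond is treated as a freely rotating biaryl-type axis, so nothing needs to be set and the product is obtained without stereocontrol.

## Retrosynthetic overview
1. Target ⇒ hexamethoxy-4,4′-bicoumarin (7) by selective 7,7′-O-demethylation. The central OMe of each 6,7,8-trimethoxy array is the most crowded and chelation-prone.
2. Bicoumarin 7 ⇒ 2 × 2,3,4-trimethoxyphenol (4) + diethyl hexa-2,4-diynedioate (6). One double hydroarylation/lactonisation cascade closes both pyranone rings. The two inner alkyne carbons become C4 and C4′, so the C4–C4′ bond already exists in the diyne and no biaryl coupling is needed.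
3. Diyne 6 ⇐ Glaser–Hay homocoupling of two molecules of ethyl propiolate (5). Phenol 4 ⇐ Dakin-type Baeyer–Villiger oxidation and methanolysis of 2,3,4-trimethoxybenzaldehyde (1).
4. Ring order: the arenes pre-exist, and both lactone rings form together in the key step (Step 4).

## Route

**Step 1**
Reactants: 1 (2,3,4-trimethoxybenzaldehyde); 2 (mCPBA)
Product: 3 (2,3,4-trimethoxyphenyl formate)
Conditions: mCPBA, NaHCO3, CH2Cl2, 0 °C → rt
Reagents that add atoms: mCPBA, O=C(OO)c1cccc(Cl)c1 (supplies the inserted O)
Why: Electron-rich aryl aldehydes undergo Baeyer–Villiger (Dakin-type) oxidation with aryl migration to give the aryl formate. No stereocentre is formed.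

**Step 2**
Reactants: 3 (2,3,4-trimethoxyphenyl formate)
Product: 4 (2,3,4-trimethoxyphenol)
Conditions: K2CO3 (cat.), MeOH, rt, N2
Reagents that add atoms: none (MeOH only delivers H and leaves as HCO2Me)
Why: Base-mediated methanolysis of the formate ester releases the free phenol. No stereocentre is formed.

**Step 3**
Reactants: 5 (ethyl propiolate, 2 equiv; C5H6O2 each)
Product: 6 (diethyl hexa-2,4-diynedioate, C10H10O4)
Conditions: CuCl (cat.), TMEDA, O2 (air), acetone, rt
Reagents that add atoms: none (O2 is only the terminal oxidant and removes the two terminal alkyne H atoms as H2O)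
Why: Glaser–Hay oxidative homocoupling joins two terminal alkynes into the symmetrical 1,3-diyne. The balance is 2 C5H6O2 + ½ O2 → C10H10O4 + H2O. There is no stereochemistry.

**Step 4**
Reactants: 4 (2,3,4-trimethoxyphenol, 2.4 equiv); 6 (diethyl hexa-2,4-diynedioate, 1 equiv, added slowly)
Product: 7 (6,6′,7,7′,8,8′-hexamethoxy-4,4′-bi(2H-chromen-2-one))
Conditions: Pd(OAc)2 (10 mol%), TFA/CH2Cl2 1:1, rt → 45 °C, 24–48 h
Reagents that add atoms: none (Pd and TFA are catalyst or solvent and do not remain; 2 EtOH are lost)
Why: Proposed new method: a double Fujiwara-type hydroarylation/lactonisation on a 1,3-diynedioate. The closest known reaction is Pd(II)/TFA coupling of electron-rich phenols with propiolates to give coumarins (Pechmann-like). Mechanism: C6 of 4 is the most nucleophilic free site, being ortho to OH and para to the 3-OMe. It attacks the Pd(II)-activated alkyne at the inner carbon β to one ester, with anti-hydropalladation/protonolysis. This places the aryl group cis to the ester, so the phenol OH can lactonise with loss of EtOH to give a 4-alkynylcoumarin. The remaining alkynoate again has its β carbon as the inner carbon, so a second phenol adds and cyclises the same way. This forms both rings and leaves the C4–C4′ bond in place, with no stereocentre to control.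

**Step 5**
Reactants: 7 (hexamethoxy-4,4′-bicoumarin)
Product: 8 (target)
Conditions: BCl3 (3.5 equiv, 1 M in CH2Cl2), CH2Cl2, −78 → 0 °C, 2 h; then MeOH/H2O quench
Reagents that add atoms: none (BCl3 leaves as B(OH)3 or borate, and the methyl leaves as MeCl)
Why: BCl3 chelates the central OMe and a flanking OMe of each 1,2,3-trimethoxy array. Loss of the 7-methyl gives the best-stabilised phenoxide (vinylogous to the lactone C=O, as in umbelliferone) and relieves strain, the same selectivity seen for 1,2,3-trimethoxybenzene → 2,6-dimethoxyphenol. This is a Lewis-acid O-demethylation, and no stereocentre is involved.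

## Checks
- **Target match:** 8 has two 7-hydroxy-6,8-dimethoxycoumarin units joined C4–C4′. It is C22H18O10 and matches the target SMILES.
- **Atom balance, step 3:** 2 C5H6O2 + ½ O2 − H2O = C10H10O4, which is 6.
- **Atom balance, step 4:** 2 C9H12O4 + C10H10O4 − 2 C2H6O = C24H22O10, which is 7.
- **Atom balance, step 5:** C24H22O10 − 2 CH2 = C22H18O10, which is 8.
- **Functional groups:**
  - The lactone and C3=C4 alkene survive BCl3 at ≤ 0 °C.
  - OMe groups and the free phenol survive TFA at rt.
  - The ester groups in 6 are consumed only by lactonisation.
- **Stereochemistry:** there are no stereocentres to scramble.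

## Compound list
1 | 2,3,4-trimethoxybenzaldehyde | COc1ccc(C=O)c(OC)c1OC | starting material
2 | m-chloroperbenzoic acid | O=C(OO)c1cccc(Cl)c1 | starting material (reagent)
3 | 2,3,4-trimethoxyphenyl formate | COc1ccc(OC=O)c(OC)c1OC | intermediate
4 | 2,3,4-trimethoxyphenol | COc1ccc(O)c(OC)c1OC | intermediate
5 | ethyl propiolate | C#CC(=O)OCC | starting material
6 | diethyl hexa-2,4-diynedioate | CCOC(=O)C#CC#CC(=O)OCC | intermediate
7 | 6,6′,7,7′,8,8′-hexamethoxy-4,4′-bicoumarin | COc1cc2c(-c3cc(=O)oc4c(OC)c(OC)c(OC)cc34)cc(=O)oc2c(OC)c1OC | intermediate
8 | target | COc1cc2c(-c3cc(=O)oc4c(OC)c(O)c(OC)cc34)cc(=O)oc2c(OC)c1O | target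

## Totals
Total steps: 5. Longest linear sequence: 4 (1 → 3 → 4 → 7 → 8). Step 3 runs in parallel.

## Three steps most likely to fail
1. **Step 4 (double hydroarylation).**
   - Risks: stalling at the mono-coumarin, alkyne oligomerisation, and poor addition at the hindered second alkyne carbon.
   - Fallback (different approach): build 6,7,8-trimethoxy-4-tosyloxycoumarin from phenol 4 (malonic acid/POCl3, then TsCl), then do Ni-mediated reductive homocoupling (NiBr2/bpy, Zn) to give 7.
2. **Step 5 (selective 7,7′-demethylation).**
   - Risks: over-cleavage at C6 or C8, or incomplete reaction.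
   - Fallback (different approach): redo the route with a phenol carrying a 7-O-MOM group, 2,4-dimethoxy-3-(methoxymethoxy)phenol, in place of 4. The last step is then a mild HCl/MeOH deprotection, with no differentiation among OMe groups.
3. **Step 3 (Glaser–Hay of ethyl propiolate).**
   - Risks: modest yield, polymerisation, and a hazardous, reactive diyne.
   - Fallback (different approach): make dilithiobutadiyne from hexachlorobutadiene and 4 n-BuLi, then quench with 2 ClCO2Et to give 6.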